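Ring C is cut as a formal [4+2]. One partner is the four-atom unit O1–C8a–C4a–C4 of a salicylaldehyde (ring A, both prenyl groups already in place). The other is the two-carbon unit C2–C3 of 3,4-dimethoxyphenylacetylene. The key step exploits the ortho relationship of O1 and C4 on ring A. The phenol oxygen first chelates rhodium, which opens the aldehyde C–H bond for alkyne hydroacylation (C3–C4). The enone formed makes C2 the acceptor for the same oxygen (O1–C2), and a chiral bifunctional thiourea sets C2 as S. The precursors, a 4-O-silyl-3,5-diprenylsalicylaldehyde and a terminal aryl alkyne, are joined in one flask with no atom lost.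

Key step: step 3

Assumption: the sense of induction of the thiourea can be assigned by a test reaction. The quinine- and quinidine-derived catalysts are pseudo-enantiomers and both are commercial, so the series that gives 2S is used.

Step 1
Reactants: 1 2,4-dihydroxybenzaldehyde; 2 prenyl bromide (1-bromo-3-methylbut-2-ene, 2.2 equiv)
Product: 3 2,4-dihydroxy-3,5-bis(3-methylbut-2-enyl)benzaldehyde
Conditions: KOH (2.2 equiv), H2O/MeOH, 0 °C to rt; chromatography
Reagents that add atoms: none
Why: Nuclear C-prenylation of a resorcinol phenoxide (allylic SN2) in a protic medium, where hydrogen bonding to the oxide oxygens steers alkylation to C3 and C5, the only activated ring carbons, so two equivalents should give the 3,5-diprenyl compound, to be separated from mono-C- and O-alkylated material.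

Step 2
Reactants: 3 2,4-dihydroxy-3,5-bis(3-methylbut-2-enyl)benzaldehyde
Product: 4 4-(tert-butyldimethylsilyloxy)-2-hydroxy-3,5-bis(3-methylbut-2-enyl)benzaldehyde
Conditions: TBSCl (1.1 equiv), imidazole, DMF, 0 °C to rt
Reagents that add atoms: tert-butyldimethylsilyl chloride, CC(C)(C)[Si](C)(C)Cl
Why: Selective silyl ether formation, since the 2-OH is locked in a hydrogen bond to the formyl group and is far less nucleophilic than the more acidic 4-OH, which must be masked so that it cannot quench the basic catalyst of step 3.

Step 3
Reactants: 4 4-(tert-butyldimethylsilyloxy)-2-hydroxy-3,5-bis(3-methylbut-2-enyl)benzaldehyde; 5 4-ethynyl-1,2-dimethoxybenzene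
Product: 7 (2S)-7-(tert-butyldimethylsilyloxy)-2-(3,4-dimethoxyphenyl)-6,8-bis(3-methylbut-2-enyl)chroman-4-one, via silyl chalcone 6 (not isolated)
Conditions: [RhCl(cod)]2 (2.5 mol %), 1,1'-bis(diphenylphosphino)ferrocene (5 mol %), Na2CO3 (5 mol %), toluene, 80 °C, slow addition of 5; then same flask without work-up, 0 °C to rt, 9-amino-9-deoxy-epi-quinine- or 9-amino-9-deoxy-epi-quinidine-derived 3,5-bis(trifluoromethyl)phenyl thiourea (15 mol %; pseudo-enantiomer chosen for the 2S configuration)
Reagents that add atoms: none
Why: The 2-phenoxide of 4 binds monovalent rhodium and hands it the aldehyde C–H bond, giving a five-membered acyl rhodium hydride chelate that resists decarbonylation; syn hydrometalation of 5 puts hydride on the aryl-bearing carbon and rhodium on the terminal carbon, and reductive elimination forms C3–C4 of (E)-chalcone 6. The closest known reaction type is the tandem alkyne hydroacylation/oxa-Michael addition of salicylaldehydes to chroman-4-ones, joined here to the known cinchona thiourea-catalysed asymmetric cyclisation of 2'-hydroxychalcones. Ring C closes by a 6-endo-trig oxa-Michael addition of the same phenolic oxygen to C2 (O1–C2). C2 is under catalyst control: the thiourea holds the C4 carbonyl, the quinuclidine nitrogen takes the phenol proton, and only one face of the s-cis enone stays open to O1, which should give 2S with the selected catalyst series. The step needs alkyne-over-prenyl chemoselectivity (trisubstituted alkenes insert into Rh–H far more slowly than a terminal alkyne) and linear regioselectivity (secured by the polarisation and bulk of the electron-rich aryl alkyne and by the wide-bite-angle ligand). It also needs kinetic control of a reversible closure (weak base, low temperature, stopped before equilibrium).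

Step 4
Reactants: 7 (2S)-7-(tert-butyldimethylsilyloxy)-2-(3,4-dimethoxyphenyl)-6,8-bis(3-methylbut-2-enyl)chroman-4-one
Product: 8 (2S)-2-(3,4-dimethoxyphenyl)-7-hydroxy-6,8-bis(3-methylbut-2-enyl)chroman-4-one (IN0946)
Conditions: TBAF/AcOH (1:1, 1.2 equiv), THF, 0 °C
Reagents that add atoms: none
Why: Fluoride-induced desilylation of an aryl silyl ether, in which acetic acid protonates the released 7-phenoxide at once, so the base-induced retro-oxa-Michael ring opening (the only path that could scramble C2) stays closed and the prenyl groups see no strong acid.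

Compound list
1 | 2,4-dihydroxybenzaldehyde | O=Cc1ccc(O)cc1O | starting material
2 | prenyl bromide (1-bromo-3-methylbut-2-ene) | CC(C)=CCBr | starting material
3 | 2,4-dihydroxy-3,5-bis(3-methylbut-2-enyl)benzaldehyde | O=Cc1cc(CC=C(C)C)c(O)c(CC=C(C)C)c1O | intermediate
4 | 4-(tert-butyldimethylsilyloxy)-2-hydroxy-3,5-bis(3-methylbut-2-enyl)benzaldehyde | O=Cc1cc(CC=C(C)C)c(O[Si](C)(C)C(C)(C)C)c(CC=C(C)C)c1O | intermediate
5 | 4-ethynyl-1,2-dimethoxybenzene | C#Cc1ccc(OC)c(OC)c1 | starting material
6 | (E)-4'-(tert-butyldimethylsilyloxy)-2'-hydroxy-3,4-dimethoxy-3',5'-diprenylchalcone (not isolated) | COc1ccc(/C=C/C(=O)c2cc(CC=C(C)C)c(O[Si](C)(C)C(C)(C)C)c(CC=C(C)C)c2O)cc1OC | intermediate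
7 | (2S)-7-(tert-butyldimethylsilyloxy)-2-(3,4-dimethoxyphenyl)-6,8-bis(3-methylbut-2-enyl)chroman-4-one | COc1ccc([C@@H]2CC(=O)c3cc(CC=C(C)C)c(O[Si](C)(C)C(C)(C)C)c(CC=C(C)C)c3O2)cc1OC | intermediate
8 | (2S)-2-(3,4-dimethoxyphenyl)-7-hydroxy-6,8-bis(3-methylbut-2-enyl)chroman-4-one (IN0946) | COc1ccc([C@@H]2CC(=O)c3cc(CC=C(C)C)c(O)c(CC=C(C)C)c3O2)cc1OC | target

Total step count: 4. Longest linear sequence: 4 (1 → 3 → 4 → 7 → 8).

Steps most likely to fail

Step 3. The ring closure is reversible, so the enantiomeric purity may drift towards the racemate as the mixture nears equilibrium. The electron-rich enone may also close slowly. The fallback replaces asymmetric catalysis by resolution and keeps the same two-bond annulation.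
- It sets out from 4 and 5. The same rhodium hydroacylation is followed in the flask by closure with an achiral amine (DABCO, 40 °C) to give the racemic silyl flavanone F1.
- Asymmetric transfer hydrogenation follows, with RuCl(p-cymene)[(R,R)-TsDPEN] in HCO2H/Et3N, run as a kinetic resolution to about half conversion.
- This should reduce the 2R ketone to the cis-(2R,4R)-flavan-4-ol F2, which is removed by chromatography.
- The unreacted 2S ketone comes back to the route at 7.

Step 1. Control may be poor between C- and O-alkylation, and between mono-, di- and geminal alkylation. The fallback replaces phenoxide alkylation by halogenation and cross-coupling.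
- It sets out from 1. Electrophilic iodination (ICl, AcOH, rt) at the two activated positions gives 2,4-dihydroxy-3,5-diiodobenzaldehyde F3.
- A double Stille coupling follows, with tributyl(3-methylbut-2-enyl)stannane (CC(C)=CC[Sn](CCCC)(CCCC)CCCC), Pd(PPh3)4, DMF, 90 °C.
- The stannane leaves the aldehyde and the free phenols untouched and should deliver the linear prenyl groups, coming back to the route at 3.

Step 4. Partial racemisation may occur by base-induced ring opening while the 7-phenoxide is set free. The silyl ether may also be lost too early, during step 3. The fallback changes the protecting-group logic to an acid-labile acetal.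
- It sets out from 3. MOMCl and iPr2NEt in CH2Cl2 give 2-hydroxy-4-(methoxymethoxy)-3,5-diprenylbenzaldehyde F4.
- The conditions of step 3 with 5 lead, through the MOM chalcone F5 formed in the flask, to the (2S)-7-O-MOM flavanone F6.
- Dilute HCl in MeOH at rt removes the acetal under conditions in which the retro-oxa-Michael path is not open, coming back to the route at 8.

Further compounds
F1 | step 3 | racemic 7-(tert-butyldimethylsilyloxy)-2-(3,4-dimethoxyphenyl)-6,8-diprenylchroman-4-one | COc1ccc(C2CC(=O)c3cc(CC=C(C)C)c(O[Si](C)(C)C(C)(C)C)c(CC=C(C)C)c3O2)cc1OC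
F2 | step 3 | (2R,4R)-7-(tert-butyldimethylsilyloxy)-2-(3,4-dimethoxyphenyl)-6,8-diprenylchroman-4-ol | COc1ccc([C@H]2C[C@@H](O)c3cc(CC=C(C)C)c(O[Si](C)(C)C(C)(C)C)c(CC=C(C)C)c3O2)cc1OC
F3 | step 1 | 2,4-dihydroxy-3,5-diiodobenzaldehyde | O=Cc1cc(I)c(O)c(I)c1O
F4 | step 4 | 2-hydroxy-4-(methoxymethoxy)-3,5-bis(3-methylbut-2-enyl)benzaldehyde | O=Cc1cc(CC=C(C)C)c(OCOC)c(CC=C(C)C)c1O
F5 | step 4 | (E)-2'-hydroxy-4'-(methoxymethoxy)-3,4-dimethoxy-3',5'-diprenylchalcone | COCOc1c(CC=C(C)C)cc(C(=O)/C=C/c2ccc(OC)c(OC)c2)c(O)c1CC=C(C)C
F6 | step 4 | (2S)-2-(3,4-dimethoxyphenyl)-7-(methoxymethoxy)-6,8-bis(3-methylbut-2-enyl)chroman-4-one | COc1ccc([C@@H]2CC(=O)c3cc(CC=C(C)C)c(OCOC)c(CC=C(C)C)c3O2)cc1OC
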